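| flask | substrate | partner | protic impurity | remark | time |
|---|---|---|---|---|---|
| oak | 0.050 M | 0.084 M | 0.050 M | run made earlier |  |
| ash | 0.050 M | 0.18 M | 0.050 M | run made earlier |  |
| maple | 0.050 M | 0.30 M | 0.050 M | run made earlier |  |
| alder | 0.071 M | 0.10 M | 0.050 M | run made earlier |  |
| north | 0.050 M | 0.100 M | 0.0500 M |  | 15 min |
| south-west | 0.15 M | 0.400 M | 0.0500 M |  | 15 min |

- oak (time / min: product / %): 1.33: 2.1; 2.50: 2.7; 4.00: 7.2; 8.00: 18.5; 15.0: 35.8
- ash (time / min: product / %): 3.00: 10.6; 6.00: 29.3; 10.0: 50.9; 12.0: 59.7; 15.0: 70.6
- maple (time / min: product / %): 1.33: 3.6; 2.50: 12.4; 4.00: 23.8; 8.00: 50.9; 15.0: 77.7
- alder (time / min: product / %): 1.33: 1.5; 2.50: 4.4; 4.00: 9.3; 8.00: 22.3; 15.0: 42.5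

(standard deviation of a reading: 0.5 percentage points)

- which one finishes higher in amount of product, in percent of the substrate charged ("neither" within 2 percentage points) (north / south-west / neither)
- amount of product at the end, in percent of the substrate charged, north
- amount of product at the end, in percent of the substrate charged, south-west

What the protic impurity leaves of the partner comes first, taking one partner spent per impurity as a bench assumption. North's 0.500 is its leftover share: partner charged less impurity charged, as a fraction of the partner charge. The rule of thumb, at this impurity charge and 15 min, is that product follows that share. Oak at 0.405 reached 35.8%, alder at 0.500 reached 42.5%, ash at 0.722 reached 70.6%, and maple at 0.833 reached 77.7%. So north belongs beside alder, and south-west, at 0.875, a share higher than maple's, belongs beside maple.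

The rule has two borders, each a ratio of charges. Taking one partner per substrate as a further assumption, full conversion costs substrate over partner of the partner charge, and the share must pay for it. South-west needs 0.375, less than its share. North needs 0.500, about equal to its share. Alder needed 0.710, more than its share, yet its reading cost 0.302 of the partner charge. North's need is smaller than alder's, so north should stand a little above alder. The other border is impurity over partner reaching 1, where the share reaches zero; oak's ratio is 0.595. South-west's substrate charge of 0.15 M is higher than in any run tried, so this reckoning is untested there. It puts south-west near 77.7%.

The forecast named south-west, with north at 44% (39% to 50%) and south-west at 73% (58% to 83%), holding that the steep rise with partner came “probably because the impurity ties up part of it”. For south-west its figure lies lower than this reckoning.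

The higher finish goes to south-west: north 45.5%, south-west 77.9%.

    substrate → intermediate (k = 0.00190 /s)
    partner + intermediate → product (k = 0.0430 /M/s)
    partner + protic impurity → quenched reagent (k = 0.200 /M/s)

North's product cost 0.227 of the partner charge, and its share less that cost is 0.273, while north holds 27% of its partner. The neighbouring flask, north with 0.040 M of partner, has a share of −0.250, below zero, so the reckoning offers its product nothing. Partner is the limiting reagent there, with 1.2% of it left beside 28% of the impurity. That flask holds 75.1% as intermediate and 6.79% as product.

The readings were computed with constants of no real substance, and the scatter is random.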